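**Plan**

Numbering follows the germacrane skeleton: carbocycle C1–C10, C11–C13 on C7 (C12 lactone carbonyl, C13 methylene), C14 on C10, C15 on C4; open-chain compounds are named as 9,10-seco-germacranes.
Retrosynthetic cuts, in order: C9–C10 (last ring closure), the O8 ester, the C3 acetate and the lactone C12–O6 bond; then the two C=O bonds at C3 and C6, because Z-C3(O)–C4(CH3)=C5–C6(O) is the ring-opened form of a 2,5-disubstituted 3-methylfuran whose ring carbons are C3–C6 and whose methyl is C15; finally C11=C13, C11–C12, C7–C8, C6–C7 and C2–C3.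
Forward, chain assembly: 3-methylfuran is brominated at C3, C7/C11 are attached at C6 with ethylene oxide, the Z-iodobutenyl arm (C2, C1, C10, C14) is attached at C3, and the furylacetic acid goes through an auxiliary-controlled aldol (C8, C9) before C12 and C13 are added at C11.
Forward, rings: singlet oxygen opens the furan, both ketones are reduced, the gamma-lactone closes first by oxidative lactonisation, acetate and epoxy ester are introduced, and the ten-membered carbocycle closes last by Nozaki–Hiyama–Kishi reaction.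
Stereochemistry: C7 and C8 from the Evans syn-aldol with the (S)-benzyloxazolidinone; C3 and C6 from one (R)-CBS catalyst; C9 from Felkin–Anh addition anti to O8; the epoxide centres from Sharpless epoxidation of tiglyl alcohol; Z-C1=C10 from trans-hydroalumination/iodination; Z-C4=C5 from the furan.

Key step: step 14

Remark: 17 and 23 are taken as purchased; 29, 34 and F8 carry one or two transient centres that are left undefined because they disappear again; changes of the C7 descriptor (R/S) along the route reflect CIP priority changes only, the spatial arrangement is never altered.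

**Route**

Step 1
Reactants: 1 but-2-yn-1-ol
Product: 3 (2Z)-3-iodobut-2-en-1-ol, via alkenylaluminate 2 (not isolated)
Conditions: NaAlH2(OCH2CH2OMe)2 (Red-Al), THF, 0 °C → rt; then I2, THF, −78 °C
Reagents that add atoms: iodine, II
Why: Trans-hydroalumination through a five-membered alkoxyaluminate puts aluminium on the future C10 cis to the CH2O group, and iodinolysis with retention should give the Z iodoalkene that later becomes Z-C1=C10.

Step 2
Reactants: 3 (2Z)-3-iodobut-2-en-1-ol
Product: 4 (2Z)-1-bromo-3-iodobut-2-ene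
Conditions: CBr4, PPh3, CH2Cl2, 0 °C
Reagents that add atoms: carbon tetrabromide, BrC(Br)(Br)Br
Why: Appel bromination converts the primary allylic alcohol into the bromide under neutral conditions without touching the alkenyl iodide or its geometry.

Step 3
Reactants: 5 3-methylfuran
Product: 6 2-bromo-3-methylfuran
Conditions: NBS, DMF, −20 → 0 °C, dark
Reagents that add atoms: N-bromosuccinimide, O=C1CCC(=O)N1Br
Why: Electrophilic aromatic bromination should occur at the alpha position next to the methyl group (future C3), the most electron-rich site, and the bromine then blocks this position and serves as the later metalation handle.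

Step 4
Reactants: 6 2-bromo-3-methylfuran
Product: 8 2-(5-bromo-4-methylfuran-2-yl)ethan-1-ol, via bromofuryllithium 7 (not isolated)
Conditions: LDA, THF, −78 °C; then ethylene oxide, −78 → 0 °C; aq NH4Cl
Reagents that add atoms: ethylene oxide, C1CO1
Why: Deprotonation with the amide base removes the only remaining alpha hydrogen (future C6) without bromine–lithium exchange, and the furyllithium opens the epoxide (epoxide ring opening) to install C7 and C11.

Step 5
Reactants: 8 2-(5-bromo-4-methylfuran-2-yl)ethan-1-ol; 4 (2Z)-1-bromo-3-iodobut-2-ene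
Product: 10 2-{5-[(2Z)-3-iodobut-2-en-1-yl]-4-methylfuran-2-yl}ethan-1-ol, via dilithio species 9 (not isolated)
Conditions: n-BuLi (2 equiv), THF, −78 °C; then 4, −78 → 0 °C
Reagents that add atoms: none
Why: After O-deprotonation, bromine–lithium exchange gives the C3 furyllithium, which is alkylated by the allylic bromide in an SN2 reaction; exchange with the alkenyl iodide is unfavourable because the furyl anion is the more stable carbanion.

Step 6
Reactants: 10 2-{5-[(2Z)-3-iodobut-2-en-1-yl]-4-methylfuran-2-yl}ethan-1-ol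
Product: 12 {5-[(2Z)-3-iodobut-2-en-1-yl]-4-methylfuran-2-yl}acetic acid, via furylacetaldehyde 11 (not isolated)
Conditions: TEMPO (cat.), PhI(OAc)2, MeCN/H2O, 0 °C → rt
Reagents that add atoms: water, O
Why: Oxoammonium (TEMPO) oxidation in aqueous acetonitrile takes the primary alcohol through the aldehyde hydrate to the carboxylic acid under mild conditions that should leave the furan and the alkenyl iodide alone.

Step 7
Reactants: 12 {5-[(2Z)-3-iodobut-2-en-1-yl]-4-methylfuran-2-yl}acetic acid; 13 (4S)-4-benzyl-1,3-oxazolidin-2-one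
Product: 16 (4S)-4-benzyl-3-({5-[(2Z)-3-iodobut-2-en-1-yl]-4-methylfuran-2-yl}acetyl)-1,3-oxazolidin-2-one, via mixed pivalic anhydride 14 (not isolated), via lithiated oxazolidinone 15 (not isolated)
Conditions: PivCl, Et3N, THF, −20 °C; then 15 (from 13, n-BuLi, THF, −78 °C), −78 → 0 °C
Reagents that add atoms: none
Why: N-acylation of the lithiated Evans oxazolidinone by the mixed anhydride, which is attacked at the less hindered furylacetyl carbonyl.

Step 8
Reactants: 16 N-(furylacetyl)oxazolidinone; 17 2-[(tert-butyldiphenylsilyl)oxy]acetaldehyde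
Product: 19 syn-aldol adduct (7R,8S; C8 OH; C9 OTBDPS; C11 imide carbonyl), via boron enolate 18 (not isolated)
Conditions: Bu2BOTf, i-Pr2NEt, CH2Cl2, −78 → 0 °C; then 17, −78 → 0 °C; pH 7 buffer/MeOH
Reagents that add atoms: none
Why: Evans syn-aldol reaction, in which soft enolisation gives the Z boron enolate and the Zimmerman–Traxler chair, with the benzyl group shielding one enolate face, sets C7 and C8 together with the required 7,8-syn relationship and absolute configuration.

Step 9
Reactants: 19 syn-aldol adduct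
Product: 20 Weinreb amide (7R,8S; C8 OH; C9 OTBDPS)
Conditions: MeNH(OMe)·HCl, AlMe3, CH2Cl2, −20 → 0 °C
Reagents that add atoms: N,O-dimethylhydroxylamine hydrochloride, CNOC.Cl
Why: Aluminium amide transamidation of the beta-hydroxy imide (Weinreb amide formation) removes the auxiliary without retro-aldol cleavage or epimerisation at C7.

Step 10
Reactants: 20 Weinreb amide
Product: 21 C8 triethylsilyl ether of the Weinreb amide
Conditions: TESOTf, 2,6-lutidine, CH2Cl2, −78 °C
Reagents that add atoms: triethylsilyl trifluoromethanesulfonate, CC[Si](CC)(CC)OS(=O)(=O)C(F)(F)F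
Why: Silylation of the secondary alcohol with a silyl triflate and a hindered base; the triethylsilyl ether is chosen because it can later be cleaved in the presence of the primary tert-butyldiphenylsilyl ether.

Step 11
Reactants: 22 (4-methoxyphenyl)methanol; 23 tributyl(iodomethyl)stannane
Product: 24 tributyl{[(4-methoxybenzyl)oxy]methyl}stannane
Conditions: NaH, THF/DMF, 0 °C → rt
Reagents that add atoms: none
Why: Williamson etherification of the alkoxide with the primary iodide gives the alpha-alkoxystannane, the precursor of the C12 hydroxymethyl anion equivalent.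

Step 12
Reactants: 21 C8 triethylsilyl ether of the Weinreb amide; 24 tributyl{[(4-methoxybenzyl)oxy]methyl}stannane
Product: 27 C11 ketone (7R,8S; C12 OPMB; C8 OTES; C9 OTBDPS), via alkoxymethyllithium 25 (not isolated), via alkoxymethylmagnesium bromide 26 (not isolated)
Conditions: 24, n-BuLi, THF, −78 °C; MgBr2·OEt2, −78 °C; then 21, −78 → 0 °C; aq NH4Cl
Reagents that add atoms: none
Why: Tin–lithium exchange gives the alkoxymethyllithium, transmetalation to magnesium should suppress iodine–metal exchange at the alkenyl iodide and enolisation at C7, and addition to the Weinreb amide stops at the chelated tetrahedral intermediate, so the ketone appears only on work-up.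

Step 13
Reactants: 27 C11 ketone
Product: 28 furan precursor with the C11=C13 methylene (7R,8S; C12 OPMB; C8 OTES; C9 OTBDPS; Z-iodoalkene)
Conditions: Cp2TiMe2, toluene, 70 °C, dark
Reagents that add atoms: dimethyltitanocene, C[Ti](C)(C1C=CC=C1)C1C=CC=C1
Why: Petasis methylenation (titanium methylidene, oxatitanacyclobutane, loss of titanocene oxide) is non-basic, so the acidic C7–H next to the furan should not epimerise and the beta-silyloxy group should not be eliminated.

Step 14
Reactants: 28 furan precursor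
Product: 30 Z-ene-3,6-dione (7R,8S; C12 OPMB; C8 OTES; C9 OTBDPS; Z-iodoalkene), via endoperoxide 29 (not isolated)
Conditions: O2, visible light, tetraphenylporphyrin (cat.), CH2Cl2, −78 °C; then Me2S, −78 → 0 °C
Reagents that add atoms: dioxygen, O=O
Why: Singlet oxygen (energy transfer from the excited porphyrin) adds across C3 and C6 of the furan in a [4+2] cycloaddition to give the 2,3,7-trioxabicyclo[2.2.1]hept-5-ene 29, and dimethyl sulfide then takes one peroxide oxygen so that the bicycle collapses to the ene-1,4-dione, the furan oxygen and one oxygen of O2 ending as the C3 and C6 carbonyl oxygens. The closest known reaction type is the photooxygenation of 2,5-dialkylfurans with reductive work-up to cis-enediones. No ring is closed and no stereocentre is formed; the C4=C5 geometry can only be Z because C3 and C6 were held cis by the furan oxygen. The step needs chemoselectivity for the furan, and the substrate secures it because a trialkylfuran reacts with singlet oxygen far faster than the 1,1-disubstituted C11=C13 alkene (slow ene reaction) or the electron-poor iodoalkene. It also needs kinetic retention of the Z geometry and of C7 (alpha to the new C6 ketone and allylic), which low temperature, a neutral reductant and immediate reduction of 30 in step 15 should secure.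

Step 15
Reactants: 30 Z-ene-3,6-dione
Product: 31 (3S,6R)-Z-ene-3,6-diol (7S,8S; C12 OPMB; C8 OTES; C9 OTBDPS)
Conditions: (R)-2-methyl-CBS-oxazaborolidine (0.3 equiv), catecholborane, toluene/CH2Cl2, −78 °C; MeOH
Reagents that add atoms: none
Why: Corey–Bakshi–Shibata reduction, in which each ketone binds the catalyst boron anti to its alkenyl (larger) substituent, so the (R)-catalyst should give 3S and 6R in one operation; both carbonyls are reduced as borates before a Z-hydroxy enone can cyclise back towards a furan, and catecholborane does not hydroborate the C11=C13 alkene at this temperature.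

Step 16
Reactants: 31 (3S,6R)-Z-ene-3,6-diol
Product: 32 3,6,12-triol (C8 OTES; C9 OTBDPS)
Conditions: DDQ, CH2Cl2/pH 7 phosphate buffer, 0 °C
Reagents that add atoms: none
Why: Oxidative cleavage of the 4-methoxybenzyl ether by DDQ (hydride abstraction, hydrolysis of the oxocarbenium ion) frees the allylic C12 alcohol while the silyl ethers and the iodide stay.

Step 17
Reactants: 32 3,6,12-triol
Product: 35 alpha-methylene gamma-lactone (12,6-olide; C3 OH; C8 OTES; C9 OTBDPS), via hydroxy enal 33 (not isolated), via lactol 34 (not isolated)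
Conditions: TEMPO (cat.), PhI(OAc)2, CH2Cl2, rt
Reagents that add atoms: none
Why: Oxoammonium oxidation is selective for the primary allylic C12 alcohol; the enal is trapped by the C6 hydroxyl as a five-membered lactol and oxidised again (oxidative lactonisation), leaving the secondary C3 alcohol.

Step 18
Reactants: 35 alpha-methylene gamma-lactone with free C3 OH
Product: 36 C3 acetate
Conditions: Ac2O, pyridine, DMAP (cat.), CH2Cl2, 0 °C
Reagents that add atoms: acetic anhydride, CC(=O)OC(C)=O
Why: DMAP-catalysed acylation of the only free hydroxyl group.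

Step 19
Reactants: 36 C3 acetate
Product: 37 C8 alcohol (C3 OAc; lactone; C9 OTBDPS)
Conditions: HF·pyridine, pyridine, THF, 0 °C
Reagents that add atoms: none
Why: Selective desilylation, since buffered HF·pyridine cleaves the secondary triethylsilyl ether much faster than the primary tert-butyldiphenylsilyl ether and does not disturb acetate or lactone.

Step 20
Reactants: 38 tiglic acid [(2E)-2-methylbut-2-enoic acid]
Product: 39 (2E)-2-methylbut-2-en-1-ol
Conditions: LiAlH4, Et2O, 0 °C → rt
Reagents that add atoms: none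
Why: Hydride reduction of the unsaturated acid by 1,2-addition gives the allylic alcohol with the E geometry intact.

Step 21
Reactants: 39 (2E)-2-methylbut-2-en-1-ol
Product: 40 [(2R,3R)-2,3-dimethyloxiran-2-yl]methanol
Conditions: Ti(OiPr)4 (cat.), D-(−)-diisopropyl tartrate (cat.), t-BuOOH, 4 Å MS, CH2Cl2, −20 °C
Reagents that add atoms: tert-butyl hydroperoxide, CC(C)(C)OO
Why: Sharpless asymmetric epoxidation, in which the titanium tartrate complex delivers oxygen to one alkene face; D-(−)-tartrate should give the (2R,3R)-epoxy alcohol, and the E alkene fixes the relative configuration (the two methyl groups cis).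

Step 22
Reactants: 40 [(2R,3R)-2,3-dimethyloxiran-2-yl]methanol
Product: 41 (2S,3R)-2,3-dimethyloxirane-2-carboxylic acid
Conditions: RuCl3·xH2O (cat.), NaIO4, CCl4/MeCN/H2O, rt
Reagents that add atoms: water, O
Why: Ruthenium tetroxide generated in situ oxidises the primary alcohol through the aldehyde hydrate to the acid without opening the epoxide; the C2 descriptor changes from R to S by priority only.

Step 23
Reactants: 37 C8 alcohol; 41 (2S,3R)-2,3-dimethyloxirane-2-carboxylic acid
Product: 43 O8 epoxy ester (C3 OAc; lactone; C9 OTBDPS), via mixed anhydride 42 (not isolated)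
Conditions: 2,4,6-Cl3C6H2COCl, Et3N, THF, rt; then 37, DMAP, toluene, rt
Reagents that add atoms: none
Why: Yamaguchi esterification, in which DMAP attacks the mixed anhydride at the epoxy-acyl carbonyl (the aroyl carbonyl is shielded by its two ortho chlorines) and the acylpyridinium acylates the C8 hydroxyl with no change at any stereocentre.

Step 24
Reactants: 43 O8 epoxy ester
Product: 44 C9 primary alcohol
Conditions: HF·pyridine, pyridine, THF, rt
Reagents that add atoms: none
Why: Fluoride desilylation under mildly acidic, non-basic conditions should free the primary alcohol without O8-to-O9 acyl migration or epoxide opening.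

Step 25
Reactants: 44 C9 primary alcohol
Product: 45 C9 aldehyde (alpha-acyloxy aldehyde)
Conditions: Dess–Martin periodinane, NaHCO3, CH2Cl2, 0 °C → rt
Reagents that add atoms: none
Why: Dess–Martin oxidation gives the aldehyde under buffered conditions that should not epimerise C8.

Step 26
Reactants: 45 C9 aldehyde
Product: 46 CNP0299903.2 (target)
Conditions: CrCl2 (excess), NiCl2 (cat.), DMSO/THF, rt, high dilution
Reagents that add atoms: none
Why: Nozaki–Hiyama–Kishi reaction, in which nickel-catalysed activation of the alkenyl iodide and transmetalation to chromium give an alkenylchromium species with retained Z geometry that adds to the C9 aldehyde (ten-membered ring closure at C9–C10); attack anti to the C8 acyloxy group (polar Felkin–Anh) should give the 8,9-anti arrangement, 9R.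

**Compound list**

1 | but-2-yn-1-ol | CC#CCO | starting material
2 | cyclic sodium alkoxy(alkenyl)aluminate from trans-hydroalumination of 1 | CC1=CCO[Al-]1(OCCOC)OCCOC.[Na+] | intermediate (not isolated)
3 | (2Z)-3-iodobut-2-en-1-ol | OC/C=C(/C)I | intermediate
4 | (2Z)-1-bromo-3-iodobut-2-ene | BrC/C=C(/C)I | intermediate
5 | 3-methylfuran | Cc1ccoc1 | starting material
6 | 2-bromo-3-methylfuran | Cc1ccoc1Br | intermediate
7 | (5-bromo-4-methylfuran-2-yl)lithium | Cc1cc([Li])oc1Br | intermediate (not isolated)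
8 | 2-(5-bromo-4-methylfuran-2-yl)ethan-1-ol | Cc1cc(CCO)oc1Br | intermediate
9 | lithium 2-(5-lithio-4-methylfuran-2-yl)ethoxide | Cc1cc(CCO[Li])oc1[Li] | intermediate (not isolated)
10 | 2-{5-[(2Z)-3-iodobut-2-en-1-yl]-4-methylfuran-2-yl}ethan-1-ol | Cc1cc(CCO)oc1C/C=C(/C)I | intermediate
11 | {5-[(2Z)-3-iodobut-2-en-1-yl]-4-methylfuran-2-yl}acetaldehyde | Cc1cc(CC=O)oc1C/C=C(/C)I | intermediate (not isolated)
12 | {5-[(2Z)-3-iodobut-2-en-1-yl]-4-methylfuran-2-yl}acetic acid | Cc1cc(CC(=O)O)oc1C/C=C(/C)I | intermediate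
13 | (4S)-4-benzyl-1,3-oxazolidin-2-one | O=C1N[C@@H](Cc2ccccc2)CO1 | starting material
14 | mixed anhydride of 12 with pivalic acid | Cc1cc(CC(=O)OC(=O)C(C)(C)C)oc1C/C=C(/C)I | intermediate (not isolated)
15 | N-lithio-(4S)-4-benzyl-1,3-oxazolidin-2-one | O=C1N([Li])[C@@H](Cc2ccccc2)CO1 | intermediate (not isolated)
16 | (4S)-4-benzyl-3-({5-[(2Z)-3-iodobut-2-en-1-yl]-4-methylfuran-2-yl}acetyl)-1,3-oxazolidin-2-one | Cc1cc(CC(=O)N2[C@@H](Cc3ccccc3)COC2=O)oc1C/C=C(/C)I | intermediate
17 | 2-[(tert-butyldiphenylsilyl)oxy]acetaldehyde | O=CCO[Si](c1ccccc1)(c1ccccc1)C(C)(C)C | starting material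
18 | (Z)-dibutylboron enolate of 16 | CCCCB(CCCC)O/C(=C\c1cc(C)c(C/C=C(/C)I)o1)N1[C@@H](Cc2ccccc2)COC1=O | intermediate (not isolated)
19 | (4S)-4-benzyl-3-[(2R,3S)-4-[(tert-butyldiphenylsilyl)oxy]-3-hydroxy-2-{5-[(2Z)-3-iodobut-2-en-1-yl]-4-methylfuran-2-yl}butanoyl]-1,3-oxazolidin-2-one | Cc1cc([C@H](C(=O)N2[C@@H](Cc3ccccc3)COC2=O)[C@H](O)CO[Si](c3ccccc3)(c3ccccc3)C(C)(C)C)oc1C/C=C(/C)I | intermediate
20 | (2R,3S)-4-[(tert-butyldiphenylsilyl)oxy]-3-hydroxy-2-{5-[(2Z)-3-iodobut-2-en-1-yl]-4-methylfuran-2-yl}-N-methoxy-N-methylbutanamide | Cc1cc([C@H](C(=O)N(C)OC)[C@H](O)CO[Si](c2ccccc2)(c2ccccc2)C(C)(C)C)oc1C/C=C(/C)I | intermediate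
21 | (2R,3S)-4-[(tert-butyldiphenylsilyl)oxy]-2-{5-[(2Z)-3-iodobut-2-en-1-yl]-4-methylfuran-2-yl}-N-methoxy-N-methyl-3-[(triethylsilyl)oxy]butanamide | Cc1cc([C@H](C(=O)N(C)OC)[C@H](O[Si](CC)(CC)CC)CO[Si](c2ccccc2)(c2ccccc2)C(C)(C)C)oc1C/C=C(/C)I | intermediate
22 | (4-methoxyphenyl)methanol | COc1ccc(CO)cc1 | starting material
23 | tributyl(iodomethyl)stannane | CCCC[Sn](CCCC)(CCCC)CI | starting material
24 | tributyl{[(4-methoxybenzyl)oxy]methyl}stannane | CCCC[Sn](CCCC)(CCCC)COCc1ccc(OC)cc1 | intermediate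
25 | {[(4-methoxybenzyl)oxy]methyl}lithium | [Li]COCc1ccc(OC)cc1 | intermediate (not isolated)
26 | {[(4-methoxybenzyl)oxy]methyl}magnesium bromide | Br[Mg]COCc1ccc(OC)cc1 | intermediate (not isolated)
27 | (3R,4S)-5-[(tert-butyldiphenylsilyl)oxy]-3-{5-[(2Z)-3-iodobut-2-en-1-yl]-4-methylfuran-2-yl}-1-[(4-methoxybenzyl)oxy]-4-[(triethylsilyl)oxy]pentan-2-one | Cc1cc([C@H](C(=O)COCc2ccc(OC)cc2)[C@H](O[Si](CC)(CC)CC)CO[Si](c2ccccc2)(c2ccccc2)C(C)(C)C)oc1C/C=C(/C)I | intermediate
28 | 2-[(3R,4S)-5-[(tert-butyldiphenylsilyl)oxy]-2-{[(4-methoxybenzyl)oxy]methyl}-4-[(triethylsilyl)oxy]pent-1-en-3-yl]-5-[(2Z)-3-iodobut-2-en-1-yl]-4-methylfuran (furan carbons = C3–C6) | Cc1cc([C@H](C(=C)COCc2ccc(OC)cc2)[C@H](O[Si](CC)(CC)CC)CO[Si](c2ccccc2)(c2ccccc2)C(C)(C)C)oc1C/C=C(/C)I | intermediate (key-step precursor)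
29 | furan endoperoxide of 28: 2,3,7-trioxabicyclo[2.2.1]hept-5-ene with C3 and C6 as bridgeheads | CC1=CC2([C@H](C(=C)COCc3ccc(OC)cc3)[C@H](O[Si](CC)(CC)CC)CO[Si](c3ccccc3)(c3ccccc3)C(C)(C)C)OOC1(C/C=C(/C)I)O2 | intermediate (not isolated)
30 | (1(10)Z,4Z,7R,8S)-9-[(tert-butyldiphenylsilyl)oxy]-10-iodo-12-[(4-methoxybenzyl)oxy]-8-[(triethylsilyl)oxy]-9,10-seco-germacra-1(10),4,11(13)-triene-3,6-dione | I/C(C)=C\CC(=O)/C(C)=C\C(=O)[C@H](C(=C)COCc1ccc(OC)cc1)[C@H](O[Si](CC)(CC)CC)CO[Si](c1ccccc1)(c1ccccc1)C(C)(C)C | intermediate (key-step product)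
31 | (1(10)Z,3S,4Z,6R,7S,8S)-9-[(tert-butyldiphenylsilyl)oxy]-10-iodo-12-[(4-methoxybenzyl)oxy]-8-[(triethylsilyl)oxy]-9,10-seco-germacra-1(10),4,11(13)-triene-3,6-diol | I/C(C)=C\C[C@H](O)/C(C)=C\[C@@H](O)[C@H](C(=C)COCc1ccc(OC)cc1)[C@H](O[Si](CC)(CC)CC)CO[Si](c1ccccc1)(c1ccccc1)C(C)(C)C | intermediate
32 | (1(10)Z,3S,4Z,6R,7S,8S)-9-[(tert-butyldiphenylsilyl)oxy]-10-iodo-8-[(triethylsilyl)oxy]-9,10-seco-germacra-1(10),4,11(13)-triene-3,6,12-triol | I/C(C)=C\C[C@H](O)/C(C)=C\[C@@H](O)[C@H](C(=C)CO)[C@H](O[Si](CC)(CC)CC)CO[Si](c1ccccc1)(c1ccccc1)C(C)(C)C | intermediate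
33 | 3,6-dihydroxy-12-aldehyde (2-substituted acrolein) from 32 | I/C(C)=C\C[C@H](O)/C(C)=C\[C@@H](O)[C@H](C(=C)C=O)[C@H](O[Si](CC)(CC)CC)CO[Si](c1ccccc1)(c1ccccc1)C(C)(C)C | intermediate (not isolated)
34 | five-membered lactol (O6–C12) from 33 | C=C1C(O)O[C@H](/C=C(/C)[C@@H](O)C/C=C(/C)I)[C@H]1[C@H](O[Si](CC)(CC)CC)CO[Si](c1ccccc1)(c1ccccc1)C(C)(C)C | intermediate (not isolated)
35 | (1(10)Z,3S,4Z,6R,7S,8S)-9-[(tert-butyldiphenylsilyl)oxy]-3-hydroxy-10-iodo-8-[(triethylsilyl)oxy]-9,10-seco-germacra-1(10),4,11(13)-trien-12,6-olide | C=C1C(=O)O[C@H](/C=C(/C)[C@@H](O)C/C=C(/C)I)[C@H]1[C@H](O[Si](CC)(CC)CC)CO[Si](c1ccccc1)(c1ccccc1)C(C)(C)C | intermediate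
36 | (1(10)Z,3S,4Z,6R,7S,8S)-3-acetoxy-9-[(tert-butyldiphenylsilyl)oxy]-10-iodo-8-[(triethylsilyl)oxy]-9,10-seco-germacra-1(10),4,11(13)-trien-12,6-olide | C=C1C(=O)O[C@H](/C=C(/C)[C@@H](OC(C)=O)C/C=C(/C)I)[C@H]1[C@H](O[Si](CC)(CC)CC)CO[Si](c1ccccc1)(c1ccccc1)C(C)(C)C | intermediate
37 | (1(10)Z,3S,4Z,6R,7R,8S)-3-acetoxy-9-[(tert-butyldiphenylsilyl)oxy]-8-hydroxy-10-iodo-9,10-seco-germacra-1(10),4,11(13)-trien-12,6-olide | C=C1C(=O)O[C@H](/C=C(/C)[C@@H](OC(C)=O)C/C=C(/C)I)[C@H]1[C@H](O)CO[Si](c1ccccc1)(c1ccccc1)C(C)(C)C | intermediate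
38 | tiglic acid, (2E)-2-methylbut-2-enoic acid | C/C=C(\C)C(=O)O | starting material
39 | (2E)-2-methylbut-2-en-1-ol | C/C=C(\C)CO | intermediate
40 | [(2R,3R)-2,3-dimethyloxiran-2-yl]methanol | OC[C@@]1(C)O[C@@H]1C | intermediate
41 | (2S,3R)-2,3-dimethyloxirane-2-carboxylic acid | OC(=O)[C@@]1(C)O[C@@H]1C | intermediate
42 | mixed anhydride of 41 with 2,4,6-trichlorobenzoic acid | O=C(OC(=O)[C@@]1(C)O[C@@H]1C)c1c(Cl)cc(Cl)cc1Cl | intermediate (not isolated)
43 | (1(10)Z,3S,4Z,6R,7S,8S)-3-acetoxy-9-[(tert-butyldiphenylsilyl)oxy]-8-{[(2S,3R)-2,3-dimethyloxiran-2-yl]carbonyloxy}-10-iodo-9,10-seco-germacra-1(10),4,11(13)-trien-12,6-olide | C=C1C(=O)O[C@H](/C=C(/C)[C@@H](OC(C)=O)C/C=C(/C)I)[C@H]1[C@H](OC(=O)[C@@]1(C)O[C@@H]1C)CO[Si](c1ccccc1)(c1ccccc1)C(C)(C)C | intermediate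
44 | the corresponding 9-hydroxy compound (3S,6R,7S,8S) | C=C1C(=O)O[C@H](/C=C(/C)[C@@H](OC(C)=O)C/C=C(/C)I)[C@H]1[C@H](OC(=O)[C@@]1(C)O[C@@H]1C)CO | intermediate
45 | the corresponding 9-oxo compound (C9 aldehyde; 3S,6R,7S,8S) | C=C1C(=O)O[C@H](/C=C(/C)[C@@H](OC(C)=O)C/C=C(/C)I)[C@H]1[C@H](OC(=O)[C@@]1(C)O[C@@H]1C)C=O | intermediate
46 | CNP0299903.2: (1(10)Z,3S,4Z,6R,7S,8S,9R)-3-acetoxy-8-{[(2S,3R)-2,3-dimethyloxiran-2-yl]carbonyloxy}-9-hydroxygermacra-1(10),4,11(13)-trien-12,6-olide | C=C1C(=O)O[C@@H]2/C=C(/C)[C@@H](OC(C)=O)C/C=C(/C)[C@@H](O)[C@@H](OC(=O)[C@@]3(C)O[C@@H]3C)[C@@H]12 | target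

**Step count and risks**

Total: 26 steps. Longest linear sequence: 20 steps (5 → 46: steps 3–10, 12–19, 23–26).

Steps most likely to fail:

1. Step 26 (C9–C10 ring closure). The likely failure is poor facial selectivity in the addition to the C9 aldehyde, because the conformation of the forming ten-membered ring can override Felkin–Anh control. The fallback sets out from 45 and comes back at 46. The ring is closed as in step 26 without regard to the C9 configuration. The epimeric carbinols are oxidised together (Dess–Martin periodinane, NaHCO3, CH2Cl2) to the single macrocyclic C9 enone F1. F1 is then reduced with (R)-2-methyl-CBS-oxazaborolidine and catecholborane at −78 °C, where the C1=C10 alkenyl group is the large substituent, which should give 9R, that is 46. C9 is then set by carbonyl reduction instead of by carbon–carbon bond formation.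

2. Step 15 (double reduction). The likely failure is loss of reagent control at C6, where the branched C7 substituent competes with the alkenyl group for the role of the large group, while C3 is reduced correctly. The fallback sets out from 30 and comes back at 36. The same reduction then delivers mainly the (3S,6S)-diol F2. Its less hindered C3 hydroxyl is acetylated selectively (Ac2O, pyridine, CH2Cl2, −20 °C) to the 3-acetate F3. A Mitsunobu reaction at C6 with chloroacetic acid (PPh3, DIAD, toluene, 0 °C) inverts that centre and gives the (6R)-chloroacetate F4. Thiourea and NaHCO3 in ethanol remove only the chloroacetyl group and give the (6R)-alcohol F5. DDQ in buffered CH2Cl2 frees the C12 alcohol to give the diol acetate F6, and the TEMPO/PhI(OAc)2 lactonisation of step 17 then gives 36 directly, so step 18 is not needed.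

3. Step 12 (C11–C12 bond). The likely failure is enolisation of the Weinreb amide at the furyl-activated C7 position (epimerisation or beta-elimination of the silyloxy group), or halogen–metal exchange at the alkenyl iodide in place of addition. The fallback sets out from 21 and comes back at 27. DIBAL-H (CH2Cl2, −78 °C) reduces 21 to the C11 aldehyde F7. A SmI2-promoted Barbier-type addition of 4-methoxybenzyl chloromethyl ether (THF, 0 °C), in which the reagent is generated in the presence of the aldehyde so that no basic organometallic accumulates, gives the C11 carbinol F8 as an epimer mixture. Dess–Martin oxidation of F8 gives 27.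

Further compounds
F1 | step 26 | macrocyclic C9 enone (9-oxo analogue of 46) | C=C1C(=O)O[C@@H]2/C=C(/C)[C@@H](OC(C)=O)C/C=C(/C)C(=O)[C@@H](OC(=O)[C@@]3(C)O[C@@H]3C)[C@@H]12
F2 | step 15 | (3S,6S)-diol, the C6 epimer of 31 | I/C(C)=C\C[C@H](O)/C(C)=C\[C@H](O)[C@H](C(=C)COCc1ccc(OC)cc1)[C@H](O[Si](CC)(CC)CC)CO[Si](c1ccccc1)(c1ccccc1)C(C)(C)C
F3 | step 15 | 3-O-acetate of F2 | I/C(C)=C\C[C@H](OC(C)=O)/C(C)=C\[C@H](O)[C@H](C(=C)COCc1ccc(OC)cc1)[C@H](O[Si](CC)(CC)CC)CO[Si](c1ccccc1)(c1ccccc1)C(C)(C)C
F4 | step 15 | (6R)-chloroacetate with 3-O-acetate | I/C(C)=C\C[C@H](OC(C)=O)/C(C)=C\[C@@H](OC(=O)CCl)[C@H](C(=C)COCc1ccc(OC)cc1)[C@H](O[Si](CC)(CC)CC)CO[Si](c1ccccc1)(c1ccccc1)C(C)(C)C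
F5 | step 15 | (3S,6R)-3-acetoxy-6-hydroxy compound with C12 OPMB | I/C(C)=C\C[C@H](OC(C)=O)/C(C)=C\[C@@H](O)[C@H](C(=C)COCc1ccc(OC)cc1)[C@H](O[Si](CC)(CC)CC)CO[Si](c1ccccc1)(c1ccccc1)C(C)(C)C
F6 | step 15 | (3S,6R)-3-acetoxy-6,12-diol | I/C(C)=C\C[C@H](OC(C)=O)/C(C)=C\[C@@H](O)[C@H](C(=C)CO)[C@H](O[Si](CC)(CC)CC)CO[Si](c1ccccc1)(c1ccccc1)C(C)(C)C
F7 | step 12 | C11 aldehyde from 21 (7R,8S) | Cc1cc([C@H](C=O)[C@H](O[Si](CC)(CC)CC)CO[Si](c2ccccc2)(c2ccccc2)C(C)(C)C)oc1C/C=C(/C)I
F8 | step 12 | C11 carbinol with C12 OPMB (C11 epimer mixture) | Cc1cc([C@H](C(O)COCc2ccc(OC)cc2)[C@H](O[Si](CC)(CC)CC)CO[Si](c2ccccc2)(c2ccccc2)C(C)(C)C)oc1C/C=C(/C)I
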